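Ring A of the flavone half is built around the hindered biaryl bond, so that bond is never formed by coupling. Ring A is a 2-arylresorcinol: C5 carries OH, C6 is bonded to C3' of the flavanone ring B, C7 carries oxygen, C8 carries H, and C4a/C8a are shared with pyranone ring C. Irradiating a 6-aryl-4-pyranon-2-yl diazomethyl ketone with an aryl siloxyalkyne should give, in one operation, ketene formation, (2+2) addition, ring opening and six-electron closure to the 5-hydroxy-6-aryl-7-siloxyflavone. The chloride on the alkyne's aryl ring later becomes boron, and enantioselective addition to a chromone builds the (2S)-flavanone.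

Key step: step 8

Assumption: no axial descriptor is given, so the biaryl axis is treated as freely rotating in the target, and the (R)-pyridine–oxazoline ligand is assigned to the (2S) product by analogy with its sense of induction on cyclic enones; a trial addition of phenylboronic acid to 26 would confirm this before the ligand antipode is committed.

Step 1
Reactants: 1 4'-benzyloxyacetophenone
Product: 2 1-[4-(benzyloxy)phenyl]butane-1,3-dione
Conditions: NaH, EtOAc, THF, 0 °C → reflux; then aq. HCl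
Reagents that add atoms: ethyl acetate, CCOC(C)=O
Why: Crossed Claisen condensation of the ketone enolate with ethyl acetate, driven by removal of the 1,3-diketone as its sodium enolate, with the benzyl ether inert to base.

Step 2
Reactants: 2 1-[4-(benzyloxy)phenyl]butane-1,3-dione; 3 diethyl oxalate
Product: 5 ethyl 6-[4-(benzyloxy)phenyl]-4-oxo-4H-pyran-2-carboxylate, via triketo ester 4 (not isolated)
Conditions: NaOEt (2.2 equiv), EtOH/THF, 0 °C → rt; then HCl/EtOH, 70 °C
Reagents that add atoms: none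
Why: Claisen condensation at the terminal methyl group of the diketone (the site that leads to a stable, doubly enolised triketo ester salt under reversible conditions) followed by acid-catalysed cyclodehydration of the 1,3,5-tricarbonyl chain, the classical route to 6-aryl-4-pyranone-2-carboxylates.

Step 3
Reactants: 5 ethyl 6-[4-(benzyloxy)phenyl]-4-oxo-4H-pyran-2-carboxylate
Product: 6 6-[4-(benzyloxy)phenyl]-4-oxo-4H-pyran-2-carboxylic acid
Conditions: LiOH·H2O (1.05 equiv), THF/H2O, 0 °C; then 1 M HCl to pH 2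
Reagents that add atoms: lithium hydroxide, [Li+].[OH-]
Why: Saponification of an ester activated by the ring oxygen and the vinylogous carbonyl should go at 0 °C with one equivalent of hydroxide, which avoids hydroxide opening of the pyranone ring.

Step 4
Reactants: 6 6-[4-(benzyloxy)phenyl]-4-oxo-4H-pyran-2-carboxylic acid
Product: 8 2-(2-diazoacetyl)-6-[4-(benzyloxy)phenyl]-4H-pyran-4-one, via acid chloride 7 (not isolated)
Conditions: (COCl)2, DMF (cat.), CH2Cl2, 0 °C → rt, evaporate; then TMSCHN2 (2.2 equiv), THF/MeCN, 0 °C → rt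
Reagents that add atoms: trimethylsilyldiazomethane, C[Si](C)(C)C=[N+]=[N-]
Why: Acylation of the diazo carbon by the acid chloride with loss of the silyl group (Arndt–Eistert-type diazoketone synthesis), using the activation that is routine for chromone-2-carboxylic acids and the silyl reagent in place of diazomethane.

Step 5
Reactants: 9 5-chlorosalicylaldehyde
Product: 10 2-(benzyloxy)-5-chlorobenzaldehyde
Conditions: BnBr, K2CO3, DMF, rt
Reagents that add atoms: benzyl bromide, BrCc1ccccc1
Why: Williamson etherification of the phenoxide in a polar aprotic solvent, with the non-enolisable aldehyde untouched.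

Step 6
Reactants: 10 2-(benzyloxy)-5-chlorobenzaldehyde
Product: 11 1-(benzyloxy)-4-chloro-2-ethynylbenzene
Conditions: dimethyl (1-diazo-2-oxopropyl)phosphonate, K2CO3, MeOH, 0 °C → rt
Reagents that add atoms: dimethyl (1-diazo-2-oxopropyl)phosphonate, CC(=O)C(=[N+]=[N-])P(=O)(OC)OC
Why: Seyferth–Gilbert homologation in its Ohira–Bestmann form, in which the diazomethylphosphonate anion freed by methanolysis adds to the aldehyde and the alkylidene carbene left after loss of phosphate and N2 rearranges to the terminal alkyne under conditions mild enough for the benzyl ether and the chloride.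

Step 7
Reactants: 11 1-(benzyloxy)-4-chloro-2-ethynylbenzene
Product: 14 {[2-(benzyloxy)-5-chlorophenyl]ethynyloxy}tri(propan-2-yl)silane, via lithium acetylide 12 (not isolated), via lithium ynolate 13 (not isolated)
Conditions: LiN(SiMe3)2 (2.1 equiv), t-BuOOH (anhydrous, 1.05 equiv), THF, −78 → 0 °C; then i-Pr3SiOTf (1.2 equiv), −78 → 0 °C; base-washed silica
Reagents that add atoms: tert-butyl hydroperoxide, CC(C)(C)OO; triisopropylsilyl trifluoromethanesulfonate, CC(C)[Si](OS(=O)(=O)C(F)(F)F)(C(C)C)C(C)C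
Why: Oxidation of a lithium acetylide to an ynolate by attack on the electrophilic oxygen of lithium tert-butyl peroxide, followed by O-silylation with the hard, bulky silyl triflate to the silyl ynol ether, using an amide base that touches neither the aryl chloride (the later boron site) nor the benzyl ether.

Step 8
Reactants: 8 2-(2-diazoacetyl)-6-[4-(benzyloxy)phenyl]-4H-pyran-4-one; 14 {[2-(benzyloxy)-5-chlorophenyl]ethynyloxy}tri(propan-2-yl)silane
Product: 19 6-[2-(benzyloxy)-5-chlorophenyl]-2-[4-(benzyloxy)phenyl]-5-hydroxy-7-[tri(propan-2-yl)silyloxy]-4H-chromen-4-one, via pyranonyl ketene 15 (not isolated), via cyclobutenone 16 (not isolated), via dienylketene 17 (not isolated), via dienone 18 (not isolated)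
Conditions: 14 (1.5 equiv), hν (365 nm), degassed ClCH2CH2Cl, 25 °C; then 80 °C
Reagents that add atoms: none
Why: Excitation of the diazoketone expels N2 and the pyranonyl group shifts to the carbene carbon (Wolff rearrangement), giving ketene 15 conjugated with the pyranone C2=C3 bond; the nucleophilic aryl-bearing carbon of 14 bonds to the ketene carbonyl carbon, and the (2+2) adduct 16 opens by a conrotatory four-electron process to dienylketene 17. Ring A is then closed by a thermal disrotatory six-electron electrocyclisation in which the ketene carbon bonds to pyranone C3 (flavone C4a–C5), and dienone 18 enolises to the phenol, whose O–H is held by the C4 carbonyl. The closest known reaction type is the photochemical Danheiser benzannulation of unsaturated and heteroaryl diazoketones with siloxyalkynes, which gives 2-substituted resorcinol monosilyl ethers; here the pyranone C=C plays the part of the vinyl group. No stereocentre is formed. The step needs regioselectivity (aryl at C6, not C8), which the polarisation of the ynol ether secures in the (2+2) step and which the closure cannot alter because C3 is the only pyranone carbon next to the ketene-bearing position. It also needs chemoselectivity, which irradiation near 365 nm secures because the diazoketone absorbs there while the aryl chloride, the benzyl ethers and the chelated 5-hydroxyflavone product are photostable, and the bulky silyl group keeps the C7 oxygen distinct from the free C5 hydroxyl.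

Step 9
Reactants: 19 6-[2-(benzyloxy)-5-chlorophenyl]-2-[4-(benzyloxy)phenyl]-5-hydroxy-7-[tri(propan-2-yl)silyloxy]-4H-chromen-4-one
Product: 21 5,7-bis(benzyloxy)-6-[2-(benzyloxy)-5-chlorophenyl]-2-[4-(benzyloxy)phenyl]-4H-chromen-4-one, via diphenol 20 (not isolated)
Conditions: CsF, BnBr (3 equiv), K2CO3, DMF, rt → 60 °C
Reagents that add atoms: benzyl bromide, BrCc1ccccc1
Why: Fluoride cleaves the aryl silyl ether and the C7 phenoxide is benzylated at once, and carbonate at 60 °C then benzylates the chelated, flanked C5 hydroxyl (Williamson etherification), so that every oxygen carries the same hydrogenolysable group and no 5-hydroxy-4-keto chelate is left to bind palladium later.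

Step 10
Reactants: 21 5,7-bis(benzyloxy)-6-[2-(benzyloxy)-5-chlorophenyl]-2-[4-(benzyloxy)phenyl]-4H-chromen-4-one
Product: 22 {4-(benzyloxy)-3-[5,7-bis(benzyloxy)-2-[4-(benzyloxy)phenyl]-4-oxo-4H-chromen-6-yl]phenyl}boronic acid
Conditions: B2(OH)4 (3 equiv), [PdCl(XPhos)(2'-aminobiphenyl-2-yl)] (C45H59ClNPPd, second-generation XPhos palladacycle, 2 mol%), XPhos (4 mol%), KOAc (3 equiv), EtOH/THF, 80 °C
Reagents that add atoms: tetrahydroxydiboron, OB(O)B(O)O
Why: Palladium-catalysed Miyaura-type borylation of the aryl chloride with tetrahydroxydiboron should give the boronic acid directly, the bulky electron-rich ligand allowing oxidative addition of zerovalent palladium to the electron-rich C–Cl bond while the flavone carbonyl and the benzyl ethers stay untouched.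

Step 11
Reactants: 23 2,4,6-trihydroxyacetophenone
Product: 24 1-[2,4-bis(benzyloxy)-6-hydroxyphenyl]ethan-1-one
Conditions: BnBr (2.1 equiv), K2CO3, acetone, reflux
Reagents that add atoms: benzyl bromide, BrCc1ccccc1
Why: Williamson etherification that should stop at the dibenzyl ether because the last ortho hydroxyl is held in a hydrogen bond to the ketone and is far less nucleophilic.

Step 12
Reactants: 24 1-[2,4-bis(benzyloxy)-6-hydroxyphenyl]ethan-1-one
Product: 26 5,7-bis(benzyloxy)-4H-chromen-4-one, via enaminone 25 (not isolated)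
Conditions: Me2NCH(OMe)2, toluene, 95 °C; then conc. HCl, CH2Cl2, 40 °C; aq. NaHCO3 wash
Reagents that add atoms: N,N-dimethylformamide dimethyl acetal, COC(OC)N(C)C
Why: Condensation of the methyl ketone with the amide acetal gives enaminone 25, and acid then triggers conjugate addition of the free ortho phenol and loss of dimethylamine (enaminone route to chromones).

Step 13
Reactants: 22 {4-(benzyloxy)-3-[5,7-bis(benzyloxy)-2-[4-(benzyloxy)phenyl]-4-oxo-4H-chromen-6-yl]phenyl}boronic acid; 26 5,7-bis(benzyloxy)-4H-chromen-4-one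
Product: 27 (2S)-5,7-bis(benzyloxy)-2-{4-(benzyloxy)-3-[5,7-bis(benzyloxy)-2-[4-(benzyloxy)phenyl]-4-oxo-4H-chromen-6-yl]phenyl}-2,3-dihydro-4H-chromen-4-one
Conditions: 26 (2 equiv), Pd(OCOCF3)2 (10 mol%), (R)-4-tert-butyl-2-(pyridin-2-yl)-4,5-dihydrooxazole (12 mol%), NH4PF6 (30 mol%), H2O (5 equiv), ClCH2CH2Cl, 60 °C
Reagents that add atoms: none
Why: Enantioselective conjugate addition of an arylboronic acid to a chromone under cationic divalent palladium catalysis (transmetalation, insertion of the chromone C2=C3 bond into the aryl–palladium bond, protonolysis of the palladium enolate), in which the tert-butyl group of the (R)-ligand should leave only the Re face of chromone C2 open and so set (2S), while the non-basic medium gives no path for retro-oxa-Michael racemisation and the 2-aryl-substituted C2=C3 bond of 22 is too hindered to compete as acceptor.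

Step 14
Reactants: 27 (2S)-5,7-bis(benzyloxy)-2-{4-(benzyloxy)-3-[5,7-bis(benzyloxy)-2-[4-(benzyloxy)phenyl]-4-oxo-4H-chromen-6-yl]phenyl}-2,3-dihydro-4H-chromen-4-one
Product: 28 (2S)-5,7-dihydroxy-2-{4-hydroxy-3-[5,7-dihydroxy-2-(4-hydroxyphenyl)-4-oxo-4H-chromen-6-yl]phenyl}-2,3-dihydro-4H-chromen-4-one
Conditions: H2 (1 atm), Pd/C (10%), THF/MeOH, rt
Reagents that add atoms: none
Why: Hydrogenolysis of the six benzyl aryl ethers under neutral conditions should leave C2 untouched (a 4'-hydroxyflavanone racemises through base-induced ring opening only), and the flavone C2=C3 bond, the carbonyl groups and the benzylic C2–O bond react far more slowly, so the reaction is stopped at the calculated hydrogen uptake.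

Compound list
1 | 4'-benzyloxyacetophenone | CC(=O)c1ccc(OCc2ccccc2)cc1 | starting material
2 | 1-[4-(benzyloxy)phenyl]butane-1,3-dione | CC(=O)CC(=O)c1ccc(OCc2ccccc2)cc1 | intermediate
3 | diethyl oxalate | CCOC(=O)C(=O)OCC | starting material
4 | ethyl 6-[4-(benzyloxy)phenyl]-2,4,6-trioxohexanoate (present as its sodium enolate) | CCOC(=O)C(=O)CC(=O)CC(=O)c1ccc(OCc2ccccc2)cc1 | intermediate
5 | ethyl 6-[4-(benzyloxy)phenyl]-4-oxo-4H-pyran-2-carboxylate | CCOC(=O)c1cc(=O)cc(-c2ccc(OCc3ccccc3)cc2)o1 | intermediate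
6 | 6-[4-(benzyloxy)phenyl]-4-oxo-4H-pyran-2-carboxylic acid | OC(=O)c1cc(=O)cc(-c2ccc(OCc3ccccc3)cc2)o1 | intermediate
7 | 6-[4-(benzyloxy)phenyl]-4-oxo-4H-pyran-2-carbonyl chloride | ClC(=O)c1cc(=O)cc(-c2ccc(OCc3ccccc3)cc2)o1 | intermediate
8 | 2-(2-diazoacetyl)-6-[4-(benzyloxy)phenyl]-4H-pyran-4-one | [N-]=[N+]=CC(=O)c1cc(=O)cc(-c2ccc(OCc3ccccc3)cc2)o1 | intermediate
9 | 5-chlorosalicylaldehyde | O=Cc1cc(Cl)ccc1O | starting material
10 | 2-(benzyloxy)-5-chlorobenzaldehyde | O=Cc1cc(Cl)ccc1OCc1ccccc1 | intermediate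
11 | 1-(benzyloxy)-4-chloro-2-ethynylbenzene | C#Cc1cc(Cl)ccc1OCc1ccccc1 | intermediate
12 | lithium [2-(benzyloxy)-5-chlorophenyl]acetylide | [Li]C#Cc1cc(Cl)ccc1OCc1ccccc1 | intermediate
13 | lithium 2-[2-(benzyloxy)-5-chlorophenyl]ethyn-1-olate | [Li]OC#Cc1cc(Cl)ccc1OCc1ccccc1 | intermediate
14 | {[2-(benzyloxy)-5-chlorophenyl]ethynyloxy}tri(propan-2-yl)silane | CC(C)[Si](OC#Cc1cc(Cl)ccc1OCc1ccccc1)(C(C)C)C(C)C | intermediate
15 | 2-[4-(benzyloxy)phenyl]-6-(2-oxoethenyl)-4H-pyran-4-one (pyranonyl ketene) | O=C=Cc1cc(=O)cc(-c2ccc(OCc3ccccc3)cc2)o1 | intermediate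
16 | 2-[2-(benzyloxy)-5-chlorophenyl]-4-{6-[4-(benzyloxy)phenyl]-4-oxo-4H-pyran-2-yl}-3-[tri(propan-2-yl)silyloxy]cyclobut-2-en-1-one (racemic at C4) | O=C1C(c2cc(Cl)ccc2OCc2ccccc2)=C(O[Si](C(C)C)(C(C)C)C(C)C)C1c1cc(=O)cc(-c2ccc(OCc3ccccc3)cc2)o1 | intermediate
17 | (3E)-2-[2-(benzyloxy)-5-chlorophenyl]-4-{6-[4-(benzyloxy)phenyl]-4-oxo-4H-pyran-2-yl}-3-[tri(propan-2-yl)silyloxy]buta-1,3-dien-1-one (dienylketene) | O=C=C(c1cc(Cl)ccc1OCc1ccccc1)/C(O[Si](C(C)C)(C(C)C)C(C)C)=C\c1cc(=O)cc(-c2ccc(OCc3ccccc3)cc2)o1 | intermediate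
18 | 6-[2-(benzyloxy)-5-chlorophenyl]-2-[4-(benzyloxy)phenyl]-7-[tri(propan-2-yl)silyloxy]-4H-chromene-4,5(4aH)-dione (racemic at C4a) | O=C1C(c2cc(Cl)ccc2OCc2ccccc2)=C(O[Si](C(C)C)(C(C)C)C(C)C)C=C2OC(c3ccc(OCc4ccccc4)cc3)=CC(=O)C12 | intermediate
19 | 6-[2-(benzyloxy)-5-chlorophenyl]-2-[4-(benzyloxy)phenyl]-5-hydroxy-7-[tri(propan-2-yl)silyloxy]-4H-chromen-4-one | CC(C)[Si](Oc1cc2oc(-c3ccc(OCc4ccccc4)cc3)cc(=O)c2c(O)c1-c1cc(Cl)ccc1OCc1ccccc1)(C(C)C)C(C)C | intermediate
20 | 6-[2-(benzyloxy)-5-chlorophenyl]-2-[4-(benzyloxy)phenyl]-5,7-dihydroxy-4H-chromen-4-one | Oc1cc2oc(-c3ccc(OCc4ccccc4)cc3)cc(=O)c2c(O)c1-c1cc(Cl)ccc1OCc1ccccc1 | intermediate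
21 | 5,7-bis(benzyloxy)-6-[2-(benzyloxy)-5-chlorophenyl]-2-[4-(benzyloxy)phenyl]-4H-chromen-4-one | O=c1cc(-c2ccc(OCc3ccccc3)cc2)oc2cc(OCc3ccccc3)c(-c3cc(Cl)ccc3OCc3ccccc3)c(OCc3ccccc3)c12 | intermediate
22 | {4-(benzyloxy)-3-[5,7-bis(benzyloxy)-2-[4-(benzyloxy)phenyl]-4-oxo-4H-chromen-6-yl]phenyl}boronic acid | O=c1cc(-c2ccc(OCc3ccccc3)cc2)oc2cc(OCc3ccccc3)c(-c3cc(B(O)O)ccc3OCc3ccccc3)c(OCc3ccccc3)c12 | intermediate
23 | 2,4,6-trihydroxyacetophenone | CC(=O)c1c(O)cc(O)cc1O | starting material
24 | 1-[2,4-bis(benzyloxy)-6-hydroxyphenyl]ethan-1-one | CC(=O)c1c(O)cc(OCc2ccccc2)cc1OCc1ccccc1 | intermediate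
25 | (2E)-1-[2,4-bis(benzyloxy)-6-hydroxyphenyl]-3-(dimethylamino)prop-2-en-1-one | CN(C)/C=C/C(=O)c1c(O)cc(OCc2ccccc2)cc1OCc1ccccc1 | intermediate
26 | 5,7-bis(benzyloxy)-4H-chromen-4-one | O=c1ccoc2cc(OCc3ccccc3)cc(OCc3ccccc3)c12 | intermediate
27 | (2S)-5,7-bis(benzyloxy)-2-{4-(benzyloxy)-3-[5,7-bis(benzyloxy)-2-[4-(benzyloxy)phenyl]-4-oxo-4H-chromen-6-yl]phenyl}-2,3-dihydro-4H-chromen-4-one | O=C1C[C@@H](c2ccc(OCc3ccccc3)c(-c3c(OCc4ccccc4)cc4oc(-c5ccc(OCc6ccccc6)cc5)cc(=O)c4c3OCc3ccccc3)c2)Oc2cc(OCc3ccccc3)cc(OCc3ccccc3)c21 | intermediate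
28 | (2S)-5,7-dihydroxy-2-{4-hydroxy-3-[5,7-dihydroxy-2-(4-hydroxyphenyl)-4-oxo-4H-chromen-6-yl]phenyl}-2,3-dihydro-4H-chromen-4-one | O=C1C[C@@H](c2ccc(O)c(-c3c(O)cc4oc(-c5ccc(O)cc5)cc(=O)c4c3O)c2)Oc2cc(O)cc(O)c21 | target

Total step count: 14. Longest linear sequence: 9 steps (steps 1, 2, 3, 4, 8, 9, 10, 13, 14, from 1).

Steps most likely to fail

Step 8. The pyranone chromophore may undergo its own photochemistry, the ketene may be trapped before the (2+2) addition, or the six-electron closure onto the electron-poor pyranone C3 may stall at the cyclobutenone. The fallback makes the biaryl bond by cross-coupling of a 6-iodoflavone; it sets out from 24 and comes back to the route at 21. Claisen–Schmidt condensation of 24 with 4-(benzyloxy)benzaldehyde (KOH, EtOH) would give (2E)-1-[2,4-bis(benzyloxy)-6-hydroxyphenyl]-3-[4-(benzyloxy)phenyl]prop-2-en-1-one F1. Oxidative cyclisation (I2 cat., DMSO, 120 °C) would give 5,7-bis(benzyloxy)-2-[4-(benzyloxy)phenyl]-4H-chromen-4-one F2. Chelation-controlled removal of the peri benzyl group (BCl3, 1.1 equiv, CH2Cl2, −78 °C) would give 7-(benzyloxy)-2-[4-(benzyloxy)phenyl]-5-hydroxy-4H-chromen-4-one F3. Iodination ortho to the free hydroxyl (benzyltrimethylammonium dichloroiodate, CaCO3, CH2Cl2/MeOH) would give 7-(benzyloxy)-2-[4-(benzyloxy)phenyl]-5-hydroxy-6-iodo-4H-chromen-4-one F4, and benzylation (BnBr, K2CO3, DMF) would give 5,7-bis(benzyloxy)-2-[4-(benzyloxy)phenyl]-6-iodo-4H-chromen-4-one F5. Suzuki–Miyaura coupling of F5 with commercial [2-(benzyloxy)-5-chlorophenyl]boronic acid (Pd(PPh3)4, a zerovalent palladium catalyst that leaves the aryl chloride alone, Na2CO3, DME/H2O, 85 °C) would give 21.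

Step 13. Protodeboronation of the electron-rich boronic acid may outrun insertion into the electron-rich, peri-substituted chromone, or the facial selectivity may be insufficient with so large an aryl group. The fallback gives up catalyst control and obtains the stereocentre by resolution; it sets out from 22 and 26 and comes back at 27. Conjugate addition with the more reactive achiral catalyst Pd(OCOCF3)2/2,2'-bipyridine (AcOH/THF/H2O, 60 °C) would give racemic 5,7-bis(benzyloxy)-2-{4-(benzyloxy)-3-[5,7-bis(benzyloxy)-2-[4-(benzyloxy)phenyl]-4-oxo-4H-chromen-6-yl]phenyl}-2,3-dihydro-4H-chromen-4-one F6. Its enantiomers would be separated by preparative chromatography on a polysaccharide chiral phase, the (2S) enantiomer being 27.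

Step 7. Oxygen transfer from the lithium peroxide to the aryl acetylide may be incomplete, or the ynolate may be silylated at carbon or hydrolysed during isolation. The fallback reaches the same ynolate from an ester instead of an alkyne (Kowalski ynolate formation); it sets out from 10 and comes back at 13, which is silylated to 14 as in step 7. Oxidative esterification of 10 (I2, KOH, MeOH, 0 °C) would give methyl 2-(benzyloxy)-5-chlorobenzoate F7. Addition of LiCHBr2 (from CH2Br2 and lithium 2,2,6,6-tetramethylpiperidide, THF, −78 °C) would give, after loss of methoxide, the lithium enolate of 1-[2-(benzyloxy)-5-chlorophenyl]-2,2-dibromoethan-1-one F8. Bromine–lithium exchange with n-BuLi at −78 °C and warming to 0 °C would trigger the carbenoid rearrangement to 13.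

Further compounds
F1 | step 8 | (2E)-1-[2,4-bis(benzyloxy)-6-hydroxyphenyl]-3-[4-(benzyloxy)phenyl]prop-2-en-1-one | O=C(/C=C/c1ccc(OCc2ccccc2)cc1)c1c(O)cc(OCc2ccccc2)cc1OCc1ccccc1
F2 | step 8 | 5,7-bis(benzyloxy)-2-[4-(benzyloxy)phenyl]-4H-chromen-4-one | O=c1cc(-c2ccc(OCc3ccccc3)cc2)oc2cc(OCc3ccccc3)cc(OCc3ccccc3)c12
F3 | step 8 | 7-(benzyloxy)-2-[4-(benzyloxy)phenyl]-5-hydroxy-4H-chromen-4-one | O=c1cc(-c2ccc(OCc3ccccc3)cc2)oc2cc(OCc3ccccc3)cc(O)c12
F4 | step 8 | 7-(benzyloxy)-2-[4-(benzyloxy)phenyl]-5-hydroxy-6-iodo-4H-chromen-4-one | O=c1cc(-c2ccc(OCc3ccccc3)cc2)oc2cc(OCc3ccccc3)c(I)c(O)c12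
F5 | step 8 | 5,7-bis(benzyloxy)-2-[4-(benzyloxy)phenyl]-6-iodo-4H-chromen-4-one | O=c1cc(-c2ccc(OCc3ccccc3)cc2)oc2cc(OCc3ccccc3)c(I)c(OCc3ccccc3)c12
F6 | step 13 | rac-5,7-bis(benzyloxy)-2-{4-(benzyloxy)-3-[5,7-bis(benzyloxy)-2-[4-(benzyloxy)phenyl]-4-oxo-4H-chromen-6-yl]phenyl}-2,3-dihydro-4H-chromen-4-one | O=C1CC(c2ccc(OCc3ccccc3)c(-c3c(OCc4ccccc4)cc4oc(-c5ccc(OCc6ccccc6)cc5)cc(=O)c4c3OCc3ccccc3)c2)Oc2cc(OCc3ccccc3)cc(OCc3ccccc3)c21
F7 | step 7 | methyl 2-(benzyloxy)-5-chlorobenzoate | COC(=O)c1cc(Cl)ccc1OCc1ccccc1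
F8 | step 7 | 1-[2-(benzyloxy)-5-chlorophenyl]-2,2-dibromoethan-1-one (as its lithium enolate) | O=C(C(Br)Br)c1cc(Cl)ccc1OCc1ccccc1
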